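**Strategy.** The route builds ring C of the middle, galloylated unit last, between two epigallocatechin-derived fragments. A chiral-acid-mediated oxa-Povarov annulation unites an aryl oxocarbenium ion (O1=C2, released from an epimeric mixed acetal on the phenol ring already bonded to C4 of the upper unit) with a (Z)-enol gallate placed on C8 of the lower unit. One operation forms C2–C3 and C4–C4a, sets C2, C3 and C4 and delivers the galloyl ester in place. It exploits the free C4a–H ortho to O1 on the phloroglucinol-type ring A of the middle unit, and the 2,4,6-trioxygenated ring A of the lower unit, which stabilises positive charge at C4 and so fixes the polarity of the alkene.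

Key step: step 10

Remark on the chemistry: the target is read as epigallocatechin-(4β→8)-epigallocatechin 3-O-gallate-(4β→8)-epigallocatechin, all three units (2R,3R), each C4–aryl bond trans to the neighbouring C3 oxygen. Flavan numbering (O1, C2, C3, C4, C4a, C5–C8, C8a) is used for each unit (upper, middle, lower). Per-O-benzylation of 1 is assumed to proceed without epimerisation at C2.

**Step 1**
Reactants: 1 (−)-epigallocatechin
Product: 2 hexa-O-benzyl-epigallocatechin
Conditions: BnBr (7.5 equiv), NaH (7.5 equiv), DMF, −40 °C → rt, argon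
Reagents that add atoms: benzyl bromide BrCc1ccccc1
Why: Williamson ether synthesis, in which sodium hydride deprotonates the five phenols and the C3 alcohol and each oxygen is benzylated by SN2, the low temperature leaving C2 and C3 untouched.

**Step 2**
Reactants: 2 hexa-O-benzyl-epigallocatechin
Product: 3 4β-(2-ethoxyethoxy)-hexa-O-benzyl-epigallocatechin
Conditions: DDQ (2 equiv), 2-ethoxyethanol (5 equiv), CH2Cl2, rt
Reagents that add atoms: 2-ethoxyethanol CCOCCO
Why: DDQ benzylic oxidation (hydride abstraction at C4, activated by the ring A oxygens) gives a C4 cation that the alcohol should capture anti to the 3-benzyloxy group, setting C4 as 4β.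

**Step 3**
Reactants: 3 4β-(2-ethoxyethoxy)-hexa-O-benzyl-epigallocatechin; 4 3,5-bis(benzyloxy)phenol
Product: 5 upper-unit phenol (4β-(2-hydroxy-4,6-bis(benzyloxy)phenyl)-hexa-O-benzyl-epigallocatechin)
Conditions: 4 (4 equiv), TMSOTf (0.2 equiv), CH2Cl2, −78 → −40 °C
Reagents that add atoms: none
Why: Lewis-acid-mediated Friedel–Crafts arylation of a flavan C4 cation, in which the phenol should react through a carbon ortho to its OH (the two are equivalent) on the face anti to the C3 substituent, as in the 4β-selective captures of 2,3-cis flavan cations, so the new bond is 3,4-trans.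

**Step 4**
Reactants: 6 3,4,5-tris(benzyloxy)benzaldehyde
Product: 7 3,4,5-tris(benzyloxy)benzaldehyde dimethyl acetal
Conditions: HC(OMe)3 (3 equiv), cat. TsOH, MeOH, rt
Reagents that add atoms: trimethyl orthoformate COC(OC)OC
Why: Acid-catalysed acetalisation, driven to completion by the orthoformate as water scavenger.

**Step 5**
Reactants: 5 upper-unit phenol; 7 3,4,5-tris(benzyloxy)benzaldehyde dimethyl acetal
Product: 9 mixed O-aryl O-methyl acetal of the upper fragment, via alpha-chloro ether 8 (not isolated)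
Conditions: 7, AcCl, cat. SOCl2, CH2Cl2, 0 °C → rt, evaporate; then 5, NaH, THF/DMF, 0 °C → rt; purification on base-washed silica
Reagents that add atoms: none
Why: Acetal-to-α-chloro-ether exchange followed by Williamson-type O-alkylation of the sodium phenoxide, as in MOM protection of phenols; the acetal carbon forms as a mixture of epimers, which does not matter because step 10 planarises it.

**Step 6**
Reactants: 2 hexa-O-benzyl-epigallocatechin
Product: 10 8-bromo-hexa-O-benzyl-epigallocatechin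
Conditions: NBS (1.0 equiv), CH2Cl2, −78 → 0 °C
Reagents that add atoms: N-bromosuccinimide O=C1CCC(=O)N1Br
Why: Electrophilic aromatic bromination, which should occur at C8 of ring A, the established site for benzylated epicatechin-type flavans.

**Step 7**
Reactants: 10 8-bromo-hexa-O-benzyl-epigallocatechin
Product: 11 8-(trimethylsilylethynyl)-hexa-O-benzyl-epigallocatechin
Conditions: trimethylsilylacetylene, PdCl2(MeCN)2 (3 mol%), XPhos (9 mol%), Cs2CO3, MeCN, 80 °C
Reagents that add atoms: trimethylsilylacetylene C#C[Si](C)(C)C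
Why: Copper-free Sonogashira coupling, the bulky electron-rich biarylphosphine enabling oxidative addition into the hindered, electron-rich aryl bromide.

**Step 8**
Reactants: 11 8-(trimethylsilylethynyl)-hexa-O-benzyl-epigallocatechin
Product: 12 8-ethynyl-hexa-O-benzyl-epigallocatechin
Conditions: cat. K2CO3, MeOH/THF, rt
Reagents that add atoms: none
Why: Base-catalysed protodesilylation (methanolysis of the alkynyl C–Si bond).

**Step 9**
Reactants: 12 8-ethynyl-hexa-O-benzyl-epigallocatechin; 13 3,4,5-tris(benzyloxy)benzoic acid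
Product: 14 lower-unit (Z)-enol gallate
Conditions: 13 (1.2 equiv), Ru(η3-CH2C(CH3)CH2)2(Ph2P(CH2)4PPh2) (5 mol%), toluene, 65 °C
Reagents that add atoms: none
Why: Ruthenium-catalysed anti-Markovnikov hydro-oxycarbonylation of a terminal alkyne through a ruthenium vinylidene, which should deliver the carboxylate to the terminal carbon and give the (Z)-enol ester.

**Step 10**
Reactants: 9 mixed O-aryl O-methyl acetal of the upper fragment; 14 lower-unit (Z)-enol gallate
Product: 17 per-O-benzylated trimer, via aryl oxocarbenium ion 15 (not isolated), via benzylic cation 16 (not isolated)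
Conditions: 3,3'-bis(2,4,6-triisopropylphenyl)-1,1'-binaphthyl-2,2'-diyl N-triflylphosphoramide (10 mol%, used as whichever enantiomer delivers the (2R,3R) galloylated unit), 5 Å molecular sieves, CH2Cl2, −60 → −30 °C
Reagents that add atoms: none
Why: Proposed new method: the chiral acid protonates the methoxy oxygen of either acetal epimer of 9 and, after loss of methanol, keeps the planar (E)-aryl oxocarbenium ion 15 as an ion pair, whose C2 is attacked by the acyloxy-bearing alkene carbon of 14 (future C3) to give benzylic cation 16, which is then closed by Friedel–Crafts attack of the only free position ortho to O1 (future C4a) on C4. The closest known reaction type is the SnCl4-promoted oxa-Povarov reaction of aryl oxocarbenium ions with styrenes, while control of its facial course by a chiral counter-anion, modelled on chiral phosphoric-acid-catalysed Povarov reactions and chiral-acid-catalysed additions to oxocarbenium ions, has not been shown. The single ring closed, ring C of the middle unit, forms in a stepwise cationic [4+2] mode (2-oxadiene C4a=C8a–O1=C2 plus alkene), its last bond by a six-membered Friedel–Crafts closure onto the quinone-methide-like cation. C2 (R) is controlled by the chiral anion, which shields one face of 15 so that both epimers of 9 converge, and C3 (R) follows from the Z geometry of 14 in an endo approach in which ring A of the lower unit lies under the cationic oxadiene, as cyclic Z-styrenes such as indene do in Povarov reactions, giving the 2,3-cis relation. C4 is set last and reversibly, since the doubly benzylic C4–aryl bond can re-ionise under the acid, so that the aryl settles anti to the 3-O-galloyl group, whose carbonyl bridges cation 16, and pseudo-axial away from the peri 5-benzyloxy group, which is the 3,4-trans (4β) arrangement. The step needs bond formation through the oxygen-bearing alkene carbon, secured by the 2,4,6-trioxygenated ring A of the lower unit that stabilises charge at the other carbon, and loss of methoxide rather than aryloxide from 9, favoured by the more basic alkyl oxygen and by removal of methanol on the sieves.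

**Step 11**
Reactants: 17 per-O-benzylated trimer
Product: 18 target trimer CNP0278699.1
Conditions: H2 (1 atm), Pd(OH)2/C, THF/MeOH/H2O, rt; filtration and lyophilisation under argon
Reagents that add atoms: none
Why: Global hydrogenolysis of the twenty benzyl ethers under conditions used for benzylated procyanidin gallates, which should leave the gallate ester, the C2–O1 bonds and the C4–aryl bonds intact and touch no stereocentre.

**Compound list**

1 | (−)-epigallocatechin, (2R,3R)-2-(3,4,5-trihydroxyphenyl)chroman-3,5,7-triol | O[C@@H]1Cc2c(O)cc(O)cc2O[C@@H]1c1cc(O)c(O)c(O)c1 | starting material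

2 | hexa-O-benzyl-epigallocatechin, (2R,3R)-3,5,7-tris(benzyloxy)-2-[3,4,5-tris(benzyloxy)phenyl]chroman | C(c1ccccc1)O[C@@H]1Cc2c(OCc3ccccc3)cc(OCc3ccccc3)cc2O[C@@H]1c1cc(OCc2ccccc2)c(OCc2ccccc2)c(OCc2ccccc2)c1 | intermediate

3 | (2R,3R)-3,5,7-tris(benzyloxy)-4β-(2-ethoxyethoxy)-2-[3,4,5-tris(benzyloxy)phenyl]chroman, alkoxy group trans to the 3-benzyloxy group | CCOCCO[C@H]1c2c(OCc3ccccc3)cc(OCc3ccccc3)cc2O[C@H](c2cc(OCc3ccccc3)c(OCc3ccccc3)c(OCc3ccccc3)c2)[C@@H]1OCc1ccccc1 | intermediate

4 | 3,5-bis(benzyloxy)phenol | Oc1cc(OCc2ccccc2)cc(OCc2ccccc2)c1 | starting material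

5 | upper-unit phenol: 3,5-bis(benzyloxy)-2-[(2R,3R)-3,5,7-tris(benzyloxy)-2-(3,4,5-tris(benzyloxy)phenyl)chroman-4β-yl]phenol, aryl trans to the 3-benzyloxy group | Oc1cc(OCc2ccccc2)cc(OCc2ccccc2)c1[C@H]1c2c(OCc3ccccc3)cc(OCc3ccccc3)cc2O[C@H](c2cc(OCc3ccccc3)c(OCc3ccccc3)c(OCc3ccccc3)c2)[C@@H]1OCc1ccccc1 | intermediate

6 | 3,4,5-tris(benzyloxy)benzaldehyde | O=Cc1cc(OCc2ccccc2)c(OCc2ccccc2)c(OCc2ccccc2)c1 | starting material

7 | 3,4,5-tris(benzyloxy)benzaldehyde dimethyl acetal | COC(OC)c1cc(OCc2ccccc2)c(OCc2ccccc2)c(OCc2ccccc2)c1 | intermediate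

8 | alpha-chloro ether: 1,2,3-tris(benzyloxy)-5-[chloro(methoxy)methyl]benzene (racemic, not isolated) | COC(Cl)c1cc(OCc2ccccc2)c(OCc2ccccc2)c(OCc2ccccc2)c1 | intermediate

9 | mixed acetal: aryl ether of 5 with the methoxy[3,4,5-tris(benzyloxy)phenyl]methyl group on the phenol oxygen (both epimers at the acetal carbon) | COC(Oc1cc(OCc2ccccc2)cc(OCc2ccccc2)c1[C@H]1c2c(OCc3ccccc3)cc(OCc3ccccc3)cc2O[C@H](c2cc(OCc3ccccc3)c(OCc3ccccc3)c(OCc3ccccc3)c2)[C@@H]1OCc1ccccc1)c1cc(OCc2ccccc2)c(OCc2ccccc2)c(OCc2ccccc2)c1 | intermediate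

10 | (2R,3R)-3,5,7-tris(benzyloxy)-8-bromo-2-[3,4,5-tris(benzyloxy)phenyl]chroman | C(c1ccccc1)O[C@@H]1Cc2c(OCc3ccccc3)cc(OCc3ccccc3)c(Br)c2O[C@@H]1c1cc(OCc2ccccc2)c(OCc2ccccc2)c(OCc2ccccc2)c1 | intermediate

11 | (2R,3R)-3,5,7-tris(benzyloxy)-2-[3,4,5-tris(benzyloxy)phenyl]-8-[(trimethylsilyl)ethynyl]chroman | C(c1ccccc1)O[C@@H]1Cc2c(OCc3ccccc3)cc(OCc3ccccc3)c(C#C[Si](C)(C)C)c2O[C@@H]1c1cc(OCc2ccccc2)c(OCc2ccccc2)c(OCc2ccccc2)c1 | intermediate

12 | (2R,3R)-3,5,7-tris(benzyloxy)-8-ethynyl-2-[3,4,5-tris(benzyloxy)phenyl]chroman | C(c1ccccc1)O[C@@H]1Cc2c(OCc3ccccc3)cc(OCc3ccccc3)c(C#C)c2O[C@@H]1c1cc(OCc2ccccc2)c(OCc2ccccc2)c(OCc2ccccc2)c1 | intermediate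

13 | 3,4,5-tris(benzyloxy)benzoic acid | OC(=O)c1cc(OCc2ccccc2)c(OCc2ccccc2)c(OCc2ccccc2)c1 | starting material

14 | (Z)-2-[(2R,3R)-3,5,7-tris(benzyloxy)-2-(3,4,5-tris(benzyloxy)phenyl)chroman-8-yl]ethenyl 3,4,5-tris(benzyloxy)benzoate | C(c1ccccc1)O[C@@H]1Cc2c(OCc3ccccc3)cc(OCc3ccccc3)c(/C=C\OC(=O)c3cc(OCc4ccccc4)c(OCc4ccccc4)c(OCc4ccccc4)c3)c2O[C@@H]1c1cc(OCc2ccccc2)c(OCc2ccccc2)c(OCc2ccccc2)c1 | intermediate

15 | (E)-aryl oxocarbenium ion from 9 by loss of methoxide (ion pair with the chiral phosphoramide anion, not isolated) | c1c(OCc2ccccc2)c(OCc2ccccc2)c(OCc2ccccc2)cc1/C=[O+]/c1cc(OCc2ccccc2)cc(OCc2ccccc2)c1[C@H]1c2c(OCc3ccccc3)cc(OCc3ccccc3)cc2O[C@H](c2cc(OCc3ccccc3)c(OCc3ccccc3)c(OCc3ccccc3)c2)[C@@H]1OCc1ccccc1 | intermediate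

16 | benzylic cation after C2–C3 bond formation, C2 and C3 as in 17, charge on the carbon attached to C8 of the lower unit (not isolated) | O=C(c1cc(OCc2ccccc2)c(OCc2ccccc2)c(OCc2ccccc2)c1)O[C@@H]([C@H](Oc1cc(OCc2ccccc2)cc(OCc2ccccc2)c1[C@H]1c2c(OCc3ccccc3)cc(OCc3ccccc3)cc2O[C@H](c2cc(OCc3ccccc3)c(OCc3ccccc3)c(OCc3ccccc3)c2)[C@@H]1OCc1ccccc1)c1cc(OCc2ccccc2)c(OCc2ccccc2)c(OCc2ccccc2)c1)[CH+]c1c(OCc2ccccc2)cc(OCc2ccccc2)c2c1O[C@H](c1cc(OCc3ccccc3)c(OCc3ccccc3)c(OCc3ccccc3)c1)[C@H](OCc1ccccc1)C2 | intermediate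

17 | per-O-benzylated trimer: the target with all seventeen phenols and both free C3 hydroxyls as benzyl ethers; middle unit (2R,3R), 2,3-cis, 3,4-trans | O=C(O[C@@H]1[C@@H](c2c(OCc5ccccc5)cc(OCc5ccccc5)c3c2O[C@H](c2cc(OCc5ccccc5)c(OCc5ccccc5)c(OCc5ccccc5)c2)[C@H](OCc5ccccc5)C3)c2c(OCc5ccccc5)cc(OCc5ccccc5)c([C@H]3c4c(OCc5ccccc5)cc(OCc5ccccc5)cc4O[C@H](c4cc(OCc5ccccc5)c(OCc5ccccc5)c(OCc5ccccc5)c4)[C@@H]3OCc5ccccc5)c2O[C@@H]1c1cc(OCc5ccccc5)c(OCc5ccccc5)c(OCc5ccccc5)c1)c1cc(OCc5ccccc5)c(OCc5ccccc5)c(OCc5ccccc5)c1 | intermediate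

18 | CNP0278699.1, epigallocatechin-(4β→8)-epigallocatechin 3-O-gallate-(4β→8)-epigallocatechin | O=C(O[C@@H]1[C@@H](c2c(O)cc(O)c3c2O[C@H](c2cc(O)c(O)c(O)c2)[C@H](O)C3)c2c(O)cc(O)c([C@H]3c4c(O)cc(O)cc4O[C@H](c4cc(O)c(O)c(O)c4)[C@@H]3O)c2O[C@@H]1c1cc(O)c(O)c(O)c1)c1cc(O)c(O)c(O)c1 | target

**Totals.** Total step count: 11. Longest linear sequence: 7 steps (1, 6, 7, 8, 9, 10, 11).

**Steps most likely to fail**

Step 10 (Proposed new method). The risks are poor facial or endo/exo selectivity at the oxocarbenium, ionisation of 9 by loss of the aryloxide instead of methoxide, and Friedel–Crafts attack of the oxocarbenium on free ring A positions instead of the alkene. The fallback is the classical interflavan coupling; it sets out from 2 and 3 and comes back at 17. Commercial (−)-epigallocatechin 3-O-gallate (O=C(O[C@@H]1Cc2c(O)cc(O)cc2O[C@@H]1c1cc(O)c(O)c(O)c1)c1cc(O)c(O)c(O)c1) would be perbenzylated (BnBr, K2CO3, DMF) to octa-O-benzyl-epigallocatechin gallate F1. Oxidation of F1 with DDQ and 2-ethoxyethanol should give its 4β-(2-ethoxyethoxy) derivative F2. F2 would be coupled with excess 2 (TMSOTf, CH2Cl2, −78 °C) through C8 of 2, anti to the participating 3-O-galloyl group, to give the protected dimer F3. Coupling of F3 with 3 under the same conditions should then occur at C8 of the galloylated unit and give 17.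

Step 5. The risks are C-alkylation of the electron-rich phenoxide and hydrolytic loss of the labile mixed acetal during isolation. The fallback replaces the O,O-acetal by a robust N,O-acetal; it sets out from 5 and 6 and comes back at the oxocarbenium ion 15. Aldehyde 6, 1H-benzotriazole and SOCl2 (toluene, reflux) would give 1-[chloro(3,4,5-tris(benzyloxy)phenyl)methyl]-1H-benzotriazole F4. The sodium phenoxide of 5 (NaH, THF) should convert F4 into the chromatographically stable α-aryloxybenzyl benzotriazole F5. F5 would be used in step 10 in place of 9, where the acid expels benzotriazole and releases 15.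

Step 3. The risks are arylation through the carbon between the two benzyloxy groups instead of the carbon ortho to OH, and self-condensation of the electrophile. The fallback attaches the upper unit last; it sets out from 4 and comes back at 17. Phenol 4 would be alkylated with 8 as in step 5 to the simple mixed acetal F6, whose two ortho positions are equivalent. F6 and 14 under the conditions of step 10 should give the protected dimer F3. Chain extension of F3 with 3 (TMSOTf, CH2Cl2, −78 °C) at C8 of the galloylated unit, as established for dimer nucleophiles, then gives 17.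

**Further compounds**

F1 | step 10 | octa-O-benzyl-(−)-epigallocatechin 3-O-gallate | O=C(O[C@@H]1Cc2c(OCc3ccccc3)cc(OCc3ccccc3)cc2O[C@@H]1c1cc(OCc2ccccc2)c(OCc2ccccc2)c(OCc2ccccc2)c1)c1cc(OCc2ccccc2)c(OCc2ccccc2)c(OCc2ccccc2)c1

F2 | step 10 | 4β-(2-ethoxyethoxy)-octa-O-benzyl-epigallocatechin 3-O-gallate, alkoxy group trans to the ester | O=C(O[C@@H]1[C@@H](OCCOCC)c2c(OCc3ccccc3)cc(OCc3ccccc3)cc2O[C@@H]1c1cc(OCc2ccccc2)c(OCc2ccccc2)c(OCc2ccccc2)c1)c1cc(OCc2ccccc2)c(OCc2ccccc2)c(OCc2ccccc2)c1

F3 | step 10 | per-O-benzylated epigallocatechin 3-O-gallate-(4β→8)-epigallocatechin dimer | O=C(O[C@@H]1[C@@H](c2c(OCc5ccccc5)cc(OCc5ccccc5)c3c2O[C@H](c2cc(OCc5ccccc5)c(OCc5ccccc5)c(OCc5ccccc5)c2)[C@H](OCc5ccccc5)C3)c2c(OCc5ccccc5)cc(OCc5ccccc5)cc2O[C@@H]1c1cc(OCc5ccccc5)c(OCc5ccccc5)c(OCc5ccccc5)c1)c1cc(OCc5ccccc5)c(OCc5ccccc5)c(OCc5ccccc5)c1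

F4 | step 5 | 1-[chloro(3,4,5-tris(benzyloxy)phenyl)methyl]-1H-benzotriazole (racemic) | ClC(n1nnc2ccccc12)c1cc(OCc2ccccc2)c(OCc2ccccc2)c(OCc2ccccc2)c1

F5 | step 5 | N,O-acetal: aryl ether of 5 with the (benzotriazol-1-yl)[3,4,5-tris(benzyloxy)phenyl]methyl group on the phenol oxygen (both epimers) | C(n1nnc2ccccc12)(Oc1cc(OCc2ccccc2)cc(OCc2ccccc2)c1[C@H]1c2c(OCc3ccccc3)cc(OCc3ccccc3)cc2O[C@H](c2cc(OCc3ccccc3)c(OCc3ccccc3)c(OCc3ccccc3)c2)[C@@H]1OCc1ccccc1)c1cc(OCc2ccccc2)c(OCc2ccccc2)c(OCc2ccccc2)c1

F6 | step 3 | 1,3-bis(benzyloxy)-5-{methoxy[3,4,5-tris(benzyloxy)phenyl]methoxy}benzene (racemic) | COC(Oc1cc(OCc2ccccc2)cc(OCc2ccccc2)c1)c1cc(OCc2ccccc2)c(OCc2ccccc2)c(OCc2ccccc2)c1
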